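Your neighbour will charge this same flask with a quarter more nucleophile than the amount you must find, so find that amount first.

electrophile 0.20 mM; solid base 0.400 mM; time 1.0 min

* the concentration of nucleophile at which the part of the electrophile that has reacted at 1.0 min is just 80%, in mM

    electrophile + nucleophile → acid set free + target (k1 = 2900 M⁻¹ s⁻¹)
    nucleophile + acid set free ⇌ protonated nucleophile, settled at all times (K2 = 4.3 × 10⁷ M⁻¹)
    acid set free + free base ⇌ salt of the base (K3 = 44000 M⁻¹, k3 = 1700 M⁻¹ s⁻¹)
    solid base ⇌ free base, rate k4*(cs4 - [free base]) while solid is left; crystals form when [free base] > cs4 (cs4 = 0.011 mM, k4 = 0.080 s⁻¹)
    2 free base → self-condensation product (k5 = 260 M⁻¹ s⁻¹)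

Begin with the rate. Each turn of the electrophile with nucleophile sets free one acid, and I take that acid to be caught by a second nucleophile, given a balance constant of 4.3 × 10⁷ M⁻¹. Divide the rate at which nucleophile falls by the rate at which electrophile falls and time drops out: one goes into the target and one is protonated, so the price is 2.00, nucleophile lost per electrophile reacted.

Leaving the solid base aside, that price asks for a charge of 0.320 mM. With this charge, each electrophile starts reacting at 55.7 min⁻¹, a time constant of 1.08 s, far shorter than the run. At half the wanted turnover, the electrophile factor is 0.600 and the nucleophile factor 0.5, so the rate stands at 0.300 of its start. At the wanted turnover the electrophile factor is 0.200 and the nucleophile factor zero, so the rate stalls there, and the minute is ample to reach that stop. My reckoning stops at that figure, with the base's share unreckoned.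

The forecast says 0.309 mM: “each acid released ties up a second nucleophile”, and it takes about 0.01 mM off for the acid taken up by the dissolved base together with the free acid left over.

The simulation gives 0.311 mM.

In that flask the first step ran quickly while free nucleophile lasted, with 73.5% of the electrophile used at 0.100 min, 77.7% at 0.250 min and 78.9% after half the time, while half the dissolving of the solid base was done by 0.208 min. At 1.00 min the half-life of nucleophile in this step, 0.10 min, is shorter than the run, against 8.0 min for the electrophile, which marks nucleophile as the limiting reagent. For your neighbour's flask, charge over price pays for 97.3% of the electrophile, and that flask reads 97.1%.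

The rate constants come from no measurement; the rest is arithmetic.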